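**Strategy**

The target is achiral and is cut at one place only: the hexasubstituted central phloroglucinol ring B. Its six carbons are C1–C6 of a methyl 3,5-dioxoheptanoate; the oxygenated ring carbons are C1, C3 and C5, the open position is C2, the benzylic arm to the methylated ring C sits on C4, and C7 is the CH2 joining C6 to the filicinic ring A. One base-mediated Claisen closure of C6 onto the C1 ester forms the last ring bond and aromatises, so the open-chain precursor, which already carries rings A and C, becomes the complete three-ring skeleton. A final butyrylation at C2 of ring B gives the target.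

Key step: step 8

Remark: the target has no stereocentre, so no enantiomer has to be controlled; enolised rings and chains are written in one tautomer each, and chain atoms C1–C7 are those of the heptanoate.

**Route**

Step 1
Reactants: 1 phloroglucinol
Product: 2 1-(2,4,6-trihydroxyphenyl)butan-1-one
Conditions: n-PrCOCl, AlCl3, PhNO2–CH2Cl2, 0 °C → 60 °C; aq. HCl
Reagents that add atoms: butanoyl chloride CCCC(Cl)=O
Why: Friedel–Crafts C-acylation of the symmetrical, highly activated triol, which stops after one acyl group because the chelated ketone deactivates the ring.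

Step 2
Reactants: 2 1-(2,4,6-trihydroxyphenyl)butan-1-one
Product: 3 butyrylfilicinic acid (2-butanoyl-3,5-dihydroxy-4,4-dimethylcyclohexa-2,5-dien-1-one)
Conditions: MeI (2.2 equiv), NaOMe (3 equiv), MeOH, 0 °C → rt; chromatography
Reagents that add atoms: iodomethane CI
Why: Base-mediated C-methylation of the acylphloroglucinol phenoxide, in which the second methyl group enters the carbon already methylated and gives the enolised gem-dimethyl triketone, which is separated from the nuclear mono- and trimethyl by-products.

Step 3
Reactants: 3 butyrylfilicinic acid; 4 acryloyl chloride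
Product: 5 6-butanoyl-5-hydroxy-8,8-dimethyl-3,4-dihydro-2H-chromene-2,7(8H)-dione (enol lactone on ring A)
Conditions: i-Pr2NEt, DMAP (cat.), CH2Cl2, −20 °C → rt
Reagents that add atoms: none
Why: Nucleophile-catalysed Michael addition–enol lactonisation (formal [3+3] annulation) places the CH2CH2CO unit on the free ring-A carbon C6 and ties it to a flanking enol oxygen; closure onto either oxygen is acceptable since both lactones open to the same chain in step 4.

Step 4
Reactants: 5 enol lactone; 6 methyl acetoacetate
Product: 7 methyl 7-(5-butanoyl-2,6-dihydroxy-3,3-dimethyl-4-oxocyclohexa-1,5-dien-1-yl)-3,5-dioxoheptanoate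
Conditions: 6 (3.3 equiv), LDA (6.6 equiv), THF, 0 °C; then 5, −78 → 0 °C; cold aq. HCl
Reagents that add atoms: none
Why: Claisen-type γ-acylation of the acetoacetate dianion by the activated enol ester; the excess dianion takes up the acidic ring-A proton and that of the new β-diketone, whose enolate is protected from a second addition.

Step 5
Reactants: 8 2-methylphloroglucinol
Product: 9 1-(2,4,6-trihydroxy-3-methylphenyl)butan-1-one
Conditions: n-PrCOCl, AlCl3, PhNO2–CH2Cl2, 0 °C → 60 °C; aq. HCl
Reagents that add atoms: butanoyl chloride CCCC(Cl)=O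
Why: Friedel–Crafts C-acylation at one of the two equivalent free ring carbons, which again stops at the monoketone.

Step 6
Reactants: 9 1-(2,4,6-trihydroxy-3-methylphenyl)butan-1-one
Product: 10 1-[3-[(dimethylamino)methyl]-2,4,6-trihydroxy-5-methylphenyl]butan-1-one
Conditions: aq. CH2O, aq. Me2NH, EtOH, 0 °C → rt
Reagents that add atoms: formaldehyde C=O; dimethylamine CNC
Why: Mannich reaction at the only unsubstituted ring carbon, kept cold with premixed amine and aldehyde so that the benzylic amine does not react further.

Step 7
Reactants: 7 ring-A dioxo ester; 10 ring-C Mannich base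
Product: 12 methyl 4-[(3-butanoyl-2,4,6-trihydroxy-5-methylphenyl)methyl]-7-(5-butanoyl-2,6-dihydroxy-3,3-dimethyl-4-oxocyclohexa-1,5-dien-1-yl)-3,5-dioxoheptanoate, via ring-C o-quinone methide 11 (not isolated)
Conditions: 1,4-dioxane, 50 °C, N2; dilute aq. HCl wash
Reagents that add atoms: none
Why: Loss of dimethylamine from the phenolic Mannich base (held afterwards as its salt by the acidic ring A) gives the o-quinone methide, which undergoes Michael addition at C4, the most acidic and most enolised carbon of 7, in preference to C2 or the fully substituted ring-A carbon, and thereby restores the aromatic ring C.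

Step 8
Reactants: 12 arm-bearing methyl 3,5-dioxoheptanoate
Product: 14 2-butanoyl-4-[[3-[(3-butanoyl-2,4,6-trihydroxy-5-methylphenyl)methyl]-2,4,6-trihydroxyphenyl]methyl]-3,5-dihydroxy-6,6-dimethylcyclohexa-2,4-dien-1-one, via ring-B cyclohexane-1,3,5-trione 13 (not isolated)
Conditions: 12 added to KHMDS (7 equiv), THF–DMPU, −78 °C → rt; then 1 M HCl, 0 °C
Reagents that add atoms: none
Why: Seven equivalents of hindered amide base ionise the five OH groups, C4–H and C2–H; by proton exchange a small share of the heptaanion carries the charge on C6 instead of C2, and this α-carbanion of the C5 ketone adds to the non-enolised C1 ester carbonyl, methoxide leaves, and trione 13 enolises at once to the aromatic ring-B triphenoxide, which drains the equilibrium. The closest known reactions are the intramolecular Claisen (Dieckmann-type) closure of δ-keto esters to cyclohexane-1,3-diones, which runs even when the ester α-carbon is the more acidic site (as in the malonate route to dimedone), and the base-induced closure of 3,5-dioxohexanoate esters and polyketo-ester polyanions to phloroglucinols. Ring B closes in the 6-exo-trig mode, and the two sp3 centres of 13 (C4 and C6) vanish on aromatisation, so no stereocentre has to be controlled. The step needs C- over O-acylation: closure through O5 to a 4-hydroxy-2-pyranone is the known side reaction of 3,5-dioxo esters, and potassium in THF–DMPU is chosen to loosen the O3/O5 chelate that holds O5 rather than C6 next to the ester. It also needs both arms to stay on: C4 remains an enolate throughout and so cannot be expelled from the ring-C quinone methide, and ring A, a dianion, is neither a leaving group for a retro-Michael reaction at C7 nor an electrophile for the chain carbanions. The non-nucleophilic base avoids retro-Claisen cleavage of the C4-substituted β-diketone.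

Step 9
Reactants: 14 trimer with free C2 on ring B
Product: 15 2-butanoyl-4-[[3-butanoyl-5-[(3-butanoyl-2,4,6-trihydroxy-5-methylphenyl)methyl]-2,4,6-trihydroxyphenyl]methyl]-3,5-dihydroxy-6,6-dimethylcyclohexa-2,4-dien-1-one (CNP0086105.0)
Conditions: (n-PrCO)2O (1.3 equiv), BF3·OEt2, 1,4-dioxane, 0 °C → rt; then aq. MeOH
Reagents that add atoms: butanoic anhydride CCCC(=O)OC(=O)CCC
Why: Friedel–Crafts acylation at the single unsubstituted carbon of the molecule, which is flanked by two hydroxyls on the most electron-rich ring; BF2 chelates are hydrolysed in the work-up.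

**Compound list**

1 | phloroglucinol | Oc1cc(O)cc(O)c1 | starting material
2 | 1-(2,4,6-trihydroxyphenyl)butan-1-one | CCCC(=O)c1c(O)cc(O)cc1O | intermediate
3 | butyrylfilicinic acid, 2-butanoyl-3,5-dihydroxy-4,4-dimethylcyclohexa-2,5-dien-1-one | CCCC(=O)C1=C(O)C(C)(C)C(O)=CC1=O | intermediate
4 | acryloyl chloride | C=CC(Cl)=O | starting material
5 | 6-butanoyl-5-hydroxy-8,8-dimethyl-3,4-dihydro-2H-chromene-2,7(8H)-dione | O=C1CCC2=C(O1)C(C)(C)C(=O)C(C(=O)CCC)=C2O | intermediate
6 | methyl acetoacetate | COC(=O)CC(C)=O | starting material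
7 | methyl 7-(5-butanoyl-2,6-dihydroxy-3,3-dimethyl-4-oxocyclohexa-1,5-dien-1-yl)-3,5-dioxoheptanoate | COC(=O)CC(=O)CC(=O)CCC1=C(O)C(C)(C)C(=O)C(C(=O)CCC)=C1O | intermediate
8 | 2-methylphloroglucinol | Cc1c(O)cc(O)cc1O | starting material
9 | 1-(2,4,6-trihydroxy-3-methylphenyl)butan-1-one | CCCC(=O)c1c(O)cc(O)c(C)c1O | intermediate
10 | 1-[3-[(dimethylamino)methyl]-2,4,6-trihydroxy-5-methylphenyl]butan-1-one | CCCC(=O)c1c(O)c(CN(C)C)c(O)c(C)c1O | intermediate
11 | 4-butanoyl-3,5-dihydroxy-2-methyl-6-methylidenecyclohexa-2,4-dien-1-one (ring-C o-quinone methide) | C=C1C(=O)C(C)=C(O)C(C(=O)CCC)=C1O | intermediate (not isolated)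
12 | methyl 4-[(3-butanoyl-2,4,6-trihydroxy-5-methylphenyl)methyl]-7-(5-butanoyl-2,6-dihydroxy-3,3-dimethyl-4-oxocyclohexa-1,5-dien-1-yl)-3,5-dioxoheptanoate | COC(=O)CC(=O)C(Cc1c(O)c(C)c(O)c(C(=O)CCC)c1O)C(=O)CCC1=C(O)C(C)(C)C(=O)C(C(=O)CCC)=C1O | intermediate
13 | ring-B cyclohexane-1,3,5-trione tautomer of 14, carrying the ring-C arm on C4 and the ring-A arm on C6 (configuration immaterial) | O=C1CC(=O)C(Cc2c(O)c(C)c(O)c(C(=O)CCC)c2O)C(=O)C1CC1=C(O)C(C)(C)C(=O)C(C(=O)CCC)=C1O | intermediate (not isolated)
14 | 2-butanoyl-4-[[3-[(3-butanoyl-2,4,6-trihydroxy-5-methylphenyl)methyl]-2,4,6-trihydroxyphenyl]methyl]-3,5-dihydroxy-6,6-dimethylcyclohexa-2,4-dien-1-one | CCCC(=O)C1=C(O)C(Cc2c(O)c(Cc3c(O)c(C)c(O)c(C(=O)CCC)c3O)c(O)cc2O)=C(O)C(C)(C)C1=O | intermediate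
15 | 2-butanoyl-4-[[3-butanoyl-5-[(3-butanoyl-2,4,6-trihydroxy-5-methylphenyl)methyl]-2,4,6-trihydroxyphenyl]methyl]-3,5-dihydroxy-6,6-dimethylcyclohexa-2,4-dien-1-one | CCCC(=O)C1=C(O)C(Cc2c(O)c(Cc3c(O)c(C)c(O)c(C(=O)CCC)c3O)c(O)c(C(=O)CCC)c2O)=C(O)C(C)(C)C1=O | target

**Count**

Total step count: 9. Longest linear sequence: 7 steps (1, 2, 3, 4, 7, 8, 9).

**Steps most likely to fail**

1. Step 8. The chain may rest as the fully enolised polyanion whose ester is too electron-rich to be attacked, it may close through the C5 enolate oxygen instead of C6 to a pyranone, or the polyanion may precipitate before it reacts. The fallback gives up the ring construction and builds the methylene bridges one at a time. It sets out from 2 and 10 and returns to the route at 15.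
   - Mannich base 10, warmed with an excess of 2 (dioxane, 50 °C), passes its quinone methide 11 to one of the two equivalent free ring carbons of 2. This gives the bridged dimer 1-[3-[(3-butanoyl-2,4,6-trihydroxy-5-methylphenyl)methyl]-2,4,6-trihydroxyphenyl]butan-1-one F1.
   - A Mannich reaction (CH2O, Me2NH, EtOH, 0 °C) at the last free ring carbon gives 1-[3-[(3-butanoyl-2,4,6-trihydroxy-5-methylphenyl)methyl]-5-[(dimethylamino)methyl]-2,4,6-trihydroxyphenyl]butan-1-one F2.
   - Warming F2 with butyrylfilicinic acid 3 joins the new quinone methide to C6 of 3 and gives 15 directly.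

2. Step 7. The quinone methide may be captured at C2 instead of C4, and the adduct may lose water from its cyclic hemiketal to give a 4H-chromene. The fallback fixes the arm on C4 by construction. It sets out from 9 and returns at 12.
   - Compound 9 and acrylic acid in methanesulfonic acid (Michael addition–lactonisation) give the dihydrocoumarin 6-butanoyl-5,7-dihydroxy-8-methyl-3,4-dihydro-2H-chromen-2-one F3.
   - Excess lithium enolate of methyl acetate (THF, −78 °C) opens the aryl lactone in a Claisen condensation to methyl 5-(3-butanoyl-2,4,6-trihydroxy-5-methylphenyl)-3-oxopentanoate F4.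
   - The polyanion of F4 (LDA, THF) is acylated at its γ-carbon by enol lactone 5, which gives 12.

3. Step 9. The Lewis acid may cleave and exchange the diarylmethane bridges (retro-Friedel–Crafts), and O-acylation may persist. The fallback uses a nitrilium electrophile at low temperature. It sets out from 14 and returns at 15.
   - Houben–Hoesch reaction (n-PrCN, ZnCl2, HCl gas, Et2O, 0 °C) at the free ring-B carbon gives the ketiminium chloride of the target F5.
   - Hydrolysis in warm water gives 15.

**Further compounds**

F1 | step 8 | 1-[3-[(3-butanoyl-2,4,6-trihydroxy-5-methylphenyl)methyl]-2,4,6-trihydroxyphenyl]butan-1-one | CCCC(=O)c1c(O)cc(O)c(Cc2c(O)c(C)c(O)c(C(=O)CCC)c2O)c1O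
F2 | step 8 | 1-[3-[(3-butanoyl-2,4,6-trihydroxy-5-methylphenyl)methyl]-5-[(dimethylamino)methyl]-2,4,6-trihydroxyphenyl]butan-1-one | CCCC(=O)c1c(O)c(CN(C)C)c(O)c(Cc2c(O)c(C)c(O)c(C(=O)CCC)c2O)c1O
F3 | step 7 | 6-butanoyl-5,7-dihydroxy-8-methyl-3,4-dihydro-2H-chromen-2-one | CCCC(=O)c1c(O)c2CCC(=O)Oc2c(C)c1O
F4 | step 7 | methyl 5-(3-butanoyl-2,4,6-trihydroxy-5-methylphenyl)-3-oxopentanoate | COC(=O)CC(=O)CCc1c(O)c(C)c(O)c(C(=O)CCC)c1O
F5 | step 9 | ketimine hydrochloride of the target (ring-B butanimidoyl in place of butanoyl) | CCCC(=O)C1=C(O)C(Cc2c(O)c(Cc3c(O)c(C)c(O)c(C(=O)CCC)c3O)c(O)c(C(=N)CCC)c2O)=C(O)C(C)(C)C1=O.Cl
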